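**Retrosynthetic overview**
- The ester is cut at the acyl C–O bond into 2,4-dihydroxy-6-undecylbenzoic acid 5 and the (R)-alcohol 11; the union runs with retention at the carbinol carbon and uses no protecting groups.
- Acid 5 comes from 5-undecylresorcinol 4 by ortho-carboxylation; 4 comes from undec-1-ene 1 and 5-bromoresorcinol 2 by B-alkyl Suzuki coupling.
- Alcohol 11 comes from (4R)-undec-10-en-4-ol 9 and 2 by B-alkyl Suzuki coupling; 9 comes from hex-5-enylmagnesium bromide and (2R)-2-propyloxirane 7, which supplies the stereocentre.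
- No ring is formed: both benzene rings are bought intact as 2.

Assumption: (2R)-2-propyloxirane is bought enantiopure (it is made on scale by hydrolytic kinetic resolution); the target stereocentre is R.

**Step 1**
Reactants: 1 undec-1-ene; 2 5-bromobenzene-1,3-diol
Product: 4 5-undecylbenzene-1,3-diol, via 9-undecyl-9-BBN 3 (not isolated)
Conditions: 1 (1.5 equiv), 9-BBN (1.5 equiv), THF, 0 °C → rt; then 2, Pd(OAc)2 (3 mol %), SPhos (6 mol %), aq K3PO4 (5 equiv), 65 °C; dilute HCl work-up
Reagents that add atoms: none
Why: Anti-Markovnikov hydroboration followed by B-alkyl Suzuki–Miyaura coupling should work because the bromide is meta to both phenoxides, so oxidative addition is not shut down and the extra base simply carries the two OH groups as phenoxides.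

**Step 2**
Reactants: 4 5-undecylbenzene-1,3-diol
Product: 5 2,4-dihydroxy-6-undecylbenzoic acid
Conditions: MeOMgOCO2Me (2 M in DMF, 6 equiv), 125 °C, 3 h; then cold 2 M HCl
Reagents that add atoms: methylmagnesium carbonate (Stiles reagent), COC(=O)O[Mg]OC
Why: Kolbe–Schmitt-type carboxylation through a magnesium phenoxide chelate delivers CO2 ortho to one OH and para to the other (the olivetolic-acid pattern), and the chelate protects the acid from decarboxylation until cold acidification.

**Step 3**
Reactants: 6 6-bromohex-1-ene; 7 (2R)-2-propyloxirane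
Product: 9 (4R)-undec-10-en-4-ol, via hex-5-enylmagnesium bromide 8 (not isolated)
Conditions: Mg, THF, rt → 40 °C; then CuI (10 mol %), 7 (0.8 equiv), THF, −30 → 0 °C; H2O quench
Reagents that add atoms: none
Why: Copper-catalysed Grignard opening of a terminal epoxide is an SN2 attack at the CH2 carbon, so no bond to the stereocentre is touched and the R centre of 7 becomes C4 of 9.

**Step 4**
Reactants: 9 (4R)-undec-10-en-4-ol; 2 5-bromobenzene-1,3-diol
Product: 11 5-[(8R)-8-hydroxyundecyl]benzene-1,3-diol, via bis-9-BBN adduct 10 (not isolated)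
Conditions: 9-BBN (2.3 equiv), THF, 0 °C → rt; then 2 (0.9 equiv), Pd(OAc)2 (3 mol %), SPhos (6 mol %), aq K3PO4 (6 equiv), 65 °C; dilute HCl work-up
Reagents that add atoms: none
Why: One equivalent of 9-BBN masks the secondary OH as a borinate and the second hydroborates the terminal alkene, after which B-alkyl Suzuki–Miyaura coupling joins the primary alkylborane to the arene and aqueous work-up frees the alcohol with C8 unchanged.

**Step 5**
Reactants: 5 2,4-dihydroxy-6-undecylbenzoic acid; 11 5-[(8R)-8-hydroxyundecyl]benzene-1,3-diol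
Product: 14 (4R)-11-(3,5-dihydroxyphenyl)undecan-4-yl 2,4-dihydroxy-6-undecylbenzoate, via O-acylisourea 12 (not isolated), via oxoketene 13 (not isolated)
Conditions: DIC (1.4 equiv), 5 (1.3 equiv, added over 2 h), THF, 0 °C → rt; then DBU (0.3 equiv), 40 °C, 6 h
Reagents that add atoms: none
Why: Proposed new method: a carbodiimide-triggered E1cB oxoketene acyl transfer with base proofreading, in which the acid adds to DIC to give O-acylisourea 12, whose doubly ortho-substituted carbonyl resists direct attack and O→N acyl shift, so phenol-assisted E1cB loss of diisopropylurea gives the sterically open oxoketene 13, which the secondary alcohol captures at the acyl carbon with retention at C4; aryl esters or anhydride formed by capture on phenols or carboxylate keep a good leaving group and are re-ionised to 13 by DBU, whereas the alkyl ester cannot ionise, so all acyl units should funnel to 14; the closest known reactions are Steglich carbodiimide esterification, quinoketene trapping from benzodioxinones, and E1cB acyl transfer of hydroxybenzoate aryl esters.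

**Compound list**
1 | undec-1-ene | C=CCCCCCCCCC | starting material
2 | 5-bromobenzene-1,3-diol (5-bromoresorcinol) | Oc1cc(O)cc(Br)c1 | starting material
3 | 9-undecyl-9-borabicyclo[3.3.1]nonane (9-undecyl-9-BBN) | CCCCCCCCCCCB1C2CCCC1CCC2 | intermediate
4 | 5-undecylbenzene-1,3-diol | CCCCCCCCCCCc1cc(O)cc(O)c1 | intermediate
5 | 2,4-dihydroxy-6-undecylbenzoic acid | CCCCCCCCCCCc1cc(O)cc(O)c1C(=O)O | intermediate
6 | 6-bromohex-1-ene | C=CCCCCBr | starting material
7 | (2R)-2-propyloxirane | CCC[C@@H]1CO1 | starting material
8 | hex-5-enylmagnesium bromide | C=CCCCC[Mg]Br | intermediate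
9 | (4R)-undec-10-en-4-ol | CCC[C@@H](O)CCCCCC=C | intermediate
10 | 9-{[(4R)-11-(9-borabicyclo[3.3.1]nonan-9-yl)undecan-4-yl]oxy}-9-borabicyclo[3.3.1]nonane (bis-9-BBN adduct) | CCC[C@@H](OB1C2CCCC1CCC2)CCCCCCCB1C2CCCC1CCC2 | intermediate
11 | 5-[(8R)-8-hydroxyundecyl]benzene-1,3-diol | CCC[C@@H](O)CCCCCCCc1cc(O)cc(O)c1 | intermediate
12 | O-(2,4-dihydroxy-6-undecylbenzoyl)-N,N'-diisopropylisourea (O-acylisourea) | CCCCCCCCCCCc1cc(O)cc(O)c1C(=O)OC(=NC(C)C)NC(C)C | intermediate
13 | 3-hydroxy-6-(oxomethylidene)-5-undecylcyclohexa-2,4-dien-1-one (oxoketene) | CCCCCCCCCCCC1=CC(O)=CC(=O)C1=C=O | intermediate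
14 | (4R)-11-(3,5-dihydroxyphenyl)undecan-4-yl 2,4-dihydroxy-6-undecylbenzoate | CCCCCCCCCCCc1cc(O)cc(O)c1C(=O)O[C@H](CCC)CCCCCCCc1cc(O)cc(O)c1 | target

**Step count**
Total steps: 5 (each one-pot hydroboration/coupling counted as one step).
Longest linear sequence: 3 steps (6 + 7 → 9 → 11 → 14, or 1 + 2 → 4 → 5 → 14).

**Steps most likely to fail, with fallbacks**

Step 5 (the proposed new esterification). Capture of the oxoketene by phenols, or an N-acylurea dead end, may win over funnelling to the alkyl ester. The fallback forms the alkyl C–O bond with inversion instead of the acyl C–O bond with retention, so it needs the enantiomeric alcohol. It sets out from Grignard reagent 8, which is opened with bought (2S)-2-propyloxirane (CCC[C@H]1CO1) under the step 3 conditions to give (4S)-undec-10-en-4-ol F3. This is treated with 9-BBN as in step 4 to give the (S)-bis-9-BBN adduct F4, which is coupled with 2 to give 5-[(8S)-8-hydroxyundecyl]benzene-1,3-diol F5. Mitsunobu esterification of F5 with acid 5 (1.5 equiv), PPh3 and DIAD in THF/toluene at 0 °C → rt then inverts C8; the carboxylic acid (pKa about 3) is the only pronucleophile ionised, so the phenols are not alkylated. The fallback comes back to the route at target 14.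

Step 4 (B-alkyl Suzuki on unprotected 5-bromoresorcinol with a borinate-bearing partner). Phenoxide binding to boron or palladium may stall the coupling. The fallback sets out from 9 through its adduct 10, which is coupled with bought 1,3-bis(benzyloxy)-5-bromobenzene (PdCl2(dppf), aq K3PO4, THF/DMF, 60 °C) to give (4R)-11-[3,5-bis(benzyloxy)phenyl]undecan-4-ol F2. Hydrogenolysis (H2, Pd/C, EtOAc/MeOH) then frees both phenols, and the fallback comes back to the route at 11.

Step 2 (direct carboxylation). The 2,6-dihydroxy regioisomer or decarboxylation on work-up may lower the yield. The fallback sets out from 4 and uses Vilsmeier–Haack formylation (POCl3, DMF, 0 °C → rt; aq NaOAc), which goes para to one OH and gives 2,4-dihydroxy-6-undecylbenzaldehyde F1. Pinnick–Lindgren oxidation (NaClO2, NaH2PO4, sulfamic acid as hypochlorite scavenger, DMSO/H2O, 0 °C) then gives the acid, and the fallback comes back to the route at 5.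

**Further compounds**
F1 | step 2 | 2,4-dihydroxy-6-undecylbenzaldehyde | CCCCCCCCCCCc1cc(O)cc(O)c1C=O
F2 | step 4 | (4R)-11-[3,5-bis(benzyloxy)phenyl]undecan-4-ol | CCC[C@@H](O)CCCCCCCc1cc(OCc2ccccc2)cc(OCc2ccccc2)c1
F3 | step 5 | (4S)-undec-10-en-4-ol | CCC[C@H](O)CCCCCC=C
F4 | step 5 | 9-{[(4S)-11-(9-borabicyclo[3.3.1]nonan-9-yl)undecan-4-yl]oxy}-9-borabicyclo[3.3.1]nonane | CCC[C@H](OB1C2CCCC1CCC2)CCCCCCCB1C2CCCC1CCC2
F5 | step 5 | 5-[(8S)-8-hydroxyundecyl]benzene-1,3-diol | CCC[C@H](O)CCCCCCCc1cc(O)cc(O)c1
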